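**Strategy.** Everything rests on disconnecting C4a–C8a, the bond shared by the dihydropyran ring C and the enolised acyltrione ring D (chromene locants O1, C2, C3, C4, C4a, C5–C8, C8a). Ring D is a 1,3,5-trioxygenated carbocycle whose quaternary C8 sits next to C8a, so it unfolds into a linear triketo ester. The key step, a polyketide-style Claisen (Dieckmann-type) closure of the acetyl carbanion (future C4a) onto the α,α-dimethyl ester carbon (future C8a), creates the complete acylfilicinic-acid ring in one operation. Formaldehyde then links it to α-humulene by a Knoevenagel/hetero-Diels–Alder reaction (ring C). Resolution, epoxidation and a cationic transannular cascade form rings A and B.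

Key step: step 2

**Numbering.** Rings C/D carry the chromene locants above. The eleven humulene ring carbons are T1–T11 (T1 = C3, T2 = C2; alkenes T1=T2, T4=T5, T8=T9; T6 is the gem-dimethyl carbon). Ring A is the cyclopentane, ring B the cycloheptane.

**Remark.** Humulene and the heterodiene are achiral, so the cycloadduct forms as a racemate and the absolute configuration is fixed by a resolution (step 4). Acid chloride 2 is taken as a catalogue compound.

Step 1
Reactants: 1 5-methylhexane-2,4-dione; 2 methyl 3-chloro-2,2-dimethyl-3-oxopropanoate
Product: 3 methyl 4-acetyl-2,2,6-trimethyl-3,5-dioxoheptanoate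
Conditions: MgCl2, pyridine, CH2Cl2, 0 °C to rt; then 1 M HCl
Reagents that add atoms: none
Why: Magnesium-chelate-directed C-acylation of a 1,3-diketone (soft enolisation): the MgCl2/pyridine enolate of 1 reacts at its central carbon with 2, whose quaternary α-carbon excludes ketene formation, and the product is shielded from further reaction as its magnesium enolate; no stereocentre is formed.

Step 2
Reactants: 3 methyl 4-acetyl-2,2,6-trimethyl-3,5-dioxoheptanoate
Product: 4 3-hydroxy-6,6-dimethyl-2-(2-methylpropanoyl)cyclohex-2-ene-1,5-dione
Conditions: LiN(iPr)2 (3.3 equiv), THF, −78 °C to 0 °C; then 1 M HCl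
Reagents that add atoms: none
Why: LiN(iPr)2 first forms the chelated triacylmethanide and then removes a proton from the acetyl CH3, and the terminal carbanion of this dianion adds to the ester carbonyl; loss of methoxide gives the trione, which is drained from the equilibrium as its enolate. The closest known reactions are the Claisen (Dieckmann-type) cyclisation of δ-keto esters to cyclohexane-1,3-diones (dimedone, syncarpic acid) and the acylation of 1,3-diketone dianions by esters. Ring D closes in a 6-(enolendo)-exo-trig mode by forming C4a–C8a. No stereocentre is created. The step needs C- and not O-attack on the ester and ionisation at the acetyl and not the isobutyryl terminus: the hard γ-carbanion at low temperature secures the first, the kinetic acidity order CH3 > CH the second. The quaternary C8 helps twice, since it makes the ester non-enolisable and imposes a gem-dimethyl (Thorpe–Ingold) bias toward closure.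

Step 3
Reactants: 4 3-hydroxy-6,6-dimethyl-2-(2-methylpropanoyl)cyclohex-2-ene-1,5-dione; 5 α-humulene
Product: 7 racemic (T1S,T2R)/(T1R,T2S) cycloadduct (hyperjapone A), via methylidene trione 6 (not isolated)
Conditions: paraformaldehyde (1.5 equiv), 5 (3 equiv), ethylenediammonium diacetate (10 mol %), 1,4-dioxane, 80 °C
Reagents that add atoms: formaldehyde (as paraformaldehyde), C=O
Why: Domino Knoevenagel condensation/inverse-electron-demand hetero-Diels–Alder reaction: C4a, the only free nucleophilic carbon of 4, condenses with formaldehyde to the 1-oxadiene 6 (its capture by a second molecule of 4 is reversible), which adds through O=C8a–C4a=CH2 to the most electron-rich, least hindered T1=T2 alkene of excess humulene with oxygen on the more substituted T2, the suprafacial addition to the E alkene placing H-T1 and CH3-T2 trans and giving both stereocentres as a racemate.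

Step 4
Reactants: 7 racemic cycloadduct
Product: 8 (T1S,T2R)-cycloadduct
Conditions: preparative HPLC, amylose tris(3,5-dimethylphenylcarbamate) stationary phase, hexane/2-propanol (0.1% HCO2H), rt
Reagents that add atoms: none
Why: Resolution by chromatography on a chiral stationary phase: the enantiomers of 7 form diastereomeric adsorbates on the polysaccharide carbamate selector, neither stereocentre can epimerise, and the (T1S,T2R) enantiomer is to be identified by comparing its electronic circular dichroism with the calculated curve.

Step 5
Reactants: 8 (T1S,T2R)-cycloadduct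
Product: 9 (T1S,T2R,T8R,T9R)-T8,T9-epoxide of 8
Conditions: mCPBA (1.05 equiv), CH2Cl2, 0 °C; aq. NaHCO3 work-up
Reagents that add atoms: mCPBA, OOC(=O)c1cccc(Cl)c1
Why: Prilezhaev epoxidation: the peracid selects the electron-rich trisubstituted T8=T9 alkene over the neopentylic disubstituted T4=T5 alkene and the deactivated vinylogous ester, and attack on the exposed outer face of the E alkene in the preferred conformation of the eleven-membered ring should give the trans (T8R,T9R) epoxide under control of the T1/T2 stereocentres.

Step 6
Reactants: 9 T8,T9-epoxide
Product: 10 target CNP0510355.1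
Conditions: p-TsOH·H2O (0.2 equiv), CH2Cl2, 0 °C to rt
Reagents that add atoms: none
Why: Acid-catalysed epoxide-opening/transannular cation–olefin cyclisation/Wagner–Meerwein ring contraction/E1 cascade: the protonated epoxide opens at tertiary T9 with backside attack by T4 of the facing (E)-T4=T5 alkene (inversion at T9, retention at carbinol T8, trans A/B fusion from the cross-ring geometry), T7 then shifts from T6 to T5 on the alkene face already bonded to T9 so that the E geometry becomes the trans relation of T3 and the side chain, and the 2-propyl cation loses a proton to give the isopropenyl group.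

**Compound list**

1 | 5-methylhexane-2,4-dione | CC(=O)CC(=O)C(C)C | starting material
2 | methyl 3-chloro-2,2-dimethyl-3-oxopropanoate | COC(=O)C(C)(C)C(Cl)=O | starting material
3 | methyl 4-acetyl-2,2,6-trimethyl-3,5-dioxoheptanoate (drawn as the triketone) | COC(=O)C(C)(C)C(=O)C(C(C)=O)C(=O)C(C)C | intermediate
4 | 3-hydroxy-6,6-dimethyl-2-(2-methylpropanoyl)cyclohex-2-ene-1,5-dione (isobutyrylfilicinic acid tautomer) | CC(C)C(=O)C1=C(O)CC(=O)C(C)(C)C1=O | intermediate
5 | α-humulene, (1E,4E,8E)-2,6,6,9-tetramethylcycloundeca-1,4,8-triene | C/C1=C\CC/C(C)=C/CC(C)(C)/C=C/C1 | starting material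
6 | 3-hydroxy-6,6-dimethyl-4-methylidene-2-(2-methylpropanoyl)cyclohex-2-ene-1,5-dione (methylidene trione) | CC(C)C(=O)C1=C(O)C(=C)C(=O)C(C)(C)C1=O | intermediate
7 | racemic cycloadduct (hyperjapone A): ring C trans-fused to the eleven-membered ring, H-T1 and CH3-T2 trans, (E)-T4=T5 and (E)-T8=T9; 1:1 mixture of both enantiomers | C1[C@H]2CC3=C(O[C@]2(C)C/C=C/C(C)(C)C/C=C(C)/C1)C(C)(C)C(=O)C(C(=O)C(C)C)=C3O.C1[C@@H]2CC3=C(O[C@@]2(C)C/C=C/C(C)(C)C/C=C(C)/C1)C(C)(C)C(=O)C(C(=O)C(C)C)=C3O | intermediate
8 | (T1S,T2R)-cycloadduct, single enantiomer of 7 | C1[C@H]2CC3=C(O[C@]2(C)C/C=C/C(C)(C)C/C=C(C)/C1)C(C)(C)C(=O)C(C(=O)C(C)C)=C3O | intermediate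
9 | (T1S,T2R,T8R,T9R)-T8,T9-epoxide of 8, trans epoxide, (E)-T4=T5 retained | C1[C@H]2CC3=C(O[C@]2(C)C/C=C/C(C)(C)C[C@H]4O[C@]4(C)C1)C(C)(C)C(=O)C(C(=O)C(C)C)=C3O | intermediate
10 | target CNP0510355.1, (T1S,T2R,T4S,T5R,T8R,T9R): trans-fused rings A/B and B/C, OH-T8 cis to CH3-T9, isopropenyl-T5 cis to H-T4 | C=C(C)[C@@H]1C[C@@H](O)[C@]2(C)CC[C@H]3CC4=C(O[C@]3(C)C[C@@H]12)C(C)(C)C(=O)C(C(=O)C(C)C)=C4O | target

**Total step count:** 6. **Longest linear sequence:** 6 steps.

**Steps most likely to fail**

Step 2. Lactonisation through the enolate oxygen (to a pyran-2,4-dione), ionisation at the isobutyryl methine or retro-Claisen fragmentation of the crowded triacylmethane may outrun the C–C closure. The fallback closes the same bond before the isobutyryl group is present. It sets out from 2: acylation of the lithium enolate of acetone (LiN(iPr)2, THF, −78 °C) gives methyl 2,2-dimethyl-3,5-dioxohexanoate F1. NaOMe in refluxing MeOH then performs the Claisen closure on this simple 3,5-dioxo ester to give filicinic acid F2. Friedel–Crafts-type C-acylation with isobutyryl chloride (AlCl3, nitrobenzene) comes back to the route at 4.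

Step 3. Michael capture of heterodiene 6 by a second molecule of 4 (methylene-bridged dimer) or a second cycloaddition on the remaining trisubstituted alkene may dominate over the 1:1 cycloaddition. The fallback separates carbon introduction from heterodiene formation. It sets out from 4: C-methylation at C4a (MeI, NaOMe, MeOH) gives 3-hydroxy-4,6,6-trimethyl-2-(2-methylpropanoyl)cyclohex-2-ene-1,5-dione (norflavesone) F3. Dehydrogenation with Ag2O and catalytic TEMPO in the presence of 5 generates 6 with no free 4 present and comes back at 7.

Step 1. O-acylation, slow reaction of the neopentyl-type acid chloride at the crowded central carbon, or deacylation of the product on work-up may erode the C-acylation. The fallback makes the hindered bond on a less crowded nucleophile and adds the small acyl group last. It sets out from 2: acylation of the kinetic lithium enolate of 3-methylbutan-2-one (LiN(iPr)2, THF, −78 °C) gives methyl 2,2,6-trimethyl-3,5-dioxoheptanoate F4. C-acetylation (acetyl chloride, MgCl2, pyridine, CH2Cl2) comes back at 3.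

**Further compounds**

F1 | step 2 | methyl 2,2-dimethyl-3,5-dioxohexanoate | CC(=O)CC(=O)C(C)(C)C(=O)OC
F2 | step 2 | filicinic acid (3,5-dihydroxy-4,4-dimethylcyclohexa-2,5-dien-1-one) | CC1(C)C(O)=CC(=O)C=C1O
F3 | step 3 | 3-hydroxy-4,6,6-trimethyl-2-(2-methylpropanoyl)cyclohex-2-ene-1,5-dione (norflavesone) | CC(C)C(=O)C1=C(O)C(C)C(=O)C(C)(C)C1=O
F4 | step 1 | methyl 2,2,6-trimethyl-3,5-dioxoheptanoate | COC(=O)C(C)(C)C(=O)CC(=O)C(C)C
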